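I decided to put every run on one clock before I judged any single reading.

| flask | X | J | G | time |
|---|---|---|---|---|
| violet | 300 mM | 240 mM | 24.0 mM |  |
| blue | 180 mM | 120 mM | 24.0 mM |  |
| red | 300 mM | 240 mM | 72.0 mM |  |
| amber | 300 mM | 120 mM | 24.0 mM |  |
| teal | 300 mM | 79.0 mM | 48.0 mM | 73 min |

| run | time / min | [Z] / mM |
|---|---|---|
| violet run | 12 | 83.8 |
| violet run | 24 | 137.4 |
| violet run | 36 | 170.3 |
| violet run | 49 | 191.1 |
| violet run | 61 | 199.8 |
| violet run | 73 | 210.1 |
| blue run | 12 | 22.0 |
| blue run | 24 | 46.7 |
| blue run | 36 | 66.8 |
| blue run | 49 | 79.7 |
| blue run | 61 | 87.8 |
| blue run | 73 | 93.9 |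
| red run | 12 | 148.6 |
| red run | 24 | 199.9 |
| red run | 36 | 218.5 |
| red run | 49 | 228.9 |
| red run | 61 | 232.2 |
| red run | 73 | 236.3 |
| amber run | 12 | 33.4 |
| amber run | 24 | 67.8 |
| amber run | 36 | 89.3 |
| amber run | 49 | 102.7 |
| amber run | 61 | 109.5 |
| amber run | 73 | 110.6 |

(readings scatter by 0.9 mM)

- Overall: X + J -> Z, with G as catalyst.
- Constant volume, constant temperature.
- An order is taken over about fifteen percent of the charge, up and down.

1. the power of [J] that the first rate follows, about the charge of the violet run; measure it at two percent of X made into Z
2. the power of [G] that the first rate follows, about the charge of the violet run; measure it at two percent of X made into Z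
3. the blue run starts with 120 mM less of X and of J than the violet run, and with no Z. Compared where both hold the same amount of X, once fifteen percent of what the blue run was charged with has turned into Z, is the blue run faster, slower or alike (within a tenth)?
4. Z in the teal run at 73 min, as a share of the X charged
5. which of these the readings show (the catalyst rests as a dimer / nothing beyond the main steps / the catalyst wakes slowly / two substrates go astray together / the substrate kills the catalyst)

Let s be the share of the X charge still present and j the share of the J charge still present. X and J leave one for one, so a rate proportional to G, X and J integrates to a simple form: ln(s/j) grows in a straight line through the origin. Its slope goes with the G charge and with the X charge minus the J charge. That is the bench rule of the second-order plot.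

I tried it on the amber run. The log read 0.576 at 24 min and 1.52 at 49 min, a slope of 0.0377 min⁻¹. At 12 min the rule asked for 0.452, but the reading was 0.208, about half of that.

So the rule has a border. The line cuts the time axis at a reading of 8.70 min, an induction period. The violet run, richer in J, cut it sooner, at 3.73 min. I therefore carried one quantity, 62.6 M·s: the wake dose, the lag times the J charge.

For the violet charge the dose gives a lag of 4.35 min. Inside a lag the awake share grows as time over lag, so Z grows with the square of time. Two percent of X then falls at 1.86 min, inside that lag. There the rate goes as the root of full rate over lag, which gave me powers of 1 in J and 0.5 in G.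

In the teal run J is the limiting reagent, with a ceiling of 26.3 % of the X charge. Its lag, taken on the J charge, is 13.2 min, well short of 73 min. The scaled slope of 0.0925 min⁻¹ leaves 0.293 % of the J charge, so I committed to 26.3 %.

The forecast gave 1.02 and 0.59 for the powers, slower for the comparison, 26 % for the teal share and the catalyst wakes slowly for the reading, on the ground that “The catalyst wakes slowly, helped by J”. Its G power stood above my 0.5.

The flask gave 1.0, 0.58, slower, 26.1 % and the catalyst wakes slowly.

    Dz + X + J → Z + Dz (8.880 L² mol⁻² min⁻¹)
    G + J → Dz + J (0.9720 L mol⁻¹ min⁻¹)

In the teal run G became Dz while J was present, and Dz made Z from X and J until, at 73 min, 26.1 % of the X charge stood as Z, below the ceiling of 26.3 %, the pace of waking barely moving that share; my estimate of its lag, from the wake dose of 62.6 M·s read off the amber run and the J charge, had been 13.2 min. The same two steps ran in the blue run, where the dose gives a lag of 8.70 min and the amber slope, scaled to the blue charges, puts a quarter of X turned at 23.2 min, against a simulated 22.7 min.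

Readings and results were computed for an exercise, and the scatter is random.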